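## The problem

Compound 8 is a pentabrominated 2,2'-dihydroxydiphenyl ether. Ring A carries a hydroxyl at C1, bromine at C2 and C4 and the ether oxygen at C6. Ring B carries the ether oxygen at C1', bromine at C3', C4' and C5' and a hydroxyl at C6', so the bridging oxygen lies ortho to a hydroxyl on both rings. There is no stereocentre, so the task is regiochemical, together with the making of a crowded, electron-poor diaryl ether. A copper-mediated aryl–oxygen coupling would have to pick one halide among several carbon–bromine bonds and joins ortho-substituted, deactivated phenols poorly; the aryl bromides also exclude hydrogenolysis, aryllithium chemistry and zerovalent palladium. On ring B the C3' and C5' bromines are para and ortho to the C6' hydroxyl, but C4' is meta to it and para to the ether oxygen, so this bromine can only be placed while the C1' oxygen is still a free phenol, and the two ring B oxygens must stay distinguishable. Free polybromophenols are easily over-brominated and oxidised, so each hydroxyl should be unmasked only when its directing effect is wanted. The enabling feature is ring A: bromine at exactly the ortho (C2) and para (C4) carbons of the C1 hydroxyl, with the ether oxygen on the other ortho carbon C6, is the pattern bromine itself produces when a cyclohexanone bearing an aryloxy group on its α-carbon is oxidised to the phenol, so ring A can enter as a saturated ketone and the ether can be made by SN2 at sp3 carbon.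

## Retrosynthesis

**8 ⇒ 7.** The C5'–Br bond is cut first. In 7, C5' is the only unsubstituted carbon ortho or para to either hydroxyl, so the forward step is a one-equivalent electrophilic bromination with a single activated site. Cutting C4'–Br at this stage would have no forward counterpart, since that carbon is meta to the free hydroxyl. The forward reaction must stop after one bromine.

**7 ⇒ 6.** The C6' hydroxyl is masked as its methyl ether (O–CH3 bond). The methyl group survives carbonate, bromine and HBr in acetic acid, keeps ring B unreactive during the key step, and is removed by BBr3 without touching aryl bromides or the diaryl ether. A benzyl ether would call for hydrogenolysis, and a silyl or acyl group would not survive the key step.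

**6 ⇒ 4 (key disconnection, through 5).** The C2–Br and C4–Br bonds are removed and ring A is taken back to the cyclohexanone oxidation level. The neighbouring cut, through either aryl–oxygen bond of 6, would demand a coupling between polybrominated partners. Returning ring A to a ketone instead turns the Csp2–O bond into a Csp3–O bond. Precursor 4 has two bromines fewer and a plain cyclohexanone in place of a tetrasubstituted arene. The forward reaction must dehydrogenate ring A, brominate only C2 and C4, leave ring B alone and avoid cyclodehydration onto ring B.

**4 ⇒ 2 + 3.** The alkyl C6–O bond is cut, giving phenol 2 and commercial α-chloroketone 3. The alternative cut at C1'–O would require arylation of a hydroxyketone with an unactivated aryl bromide. The forward step is an SN2 displacement activated by the adjacent carbonyl.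

**2 ⇒ 1.** The C4'–Br bond is cut. In 1 this carbon is para to the free hydroxyl, the oxygen that later becomes the ether bridge, so the bromine that no later hydroxyl could direct is installed here. Compound 1 is commercial and already carries the future C3' bromine para to the methoxy group.

## Roads not taken

**Alternative 1:** Ring A is cut at C2–C3 and C5–C6 and assembled from the four-carbon 1,3-bis(silyl enol ether) A2, which carries the ring B aryloxy group on its terminal carbon, and the three-carbon bromo bis-acetal A3, which brings the C4 bromine. In the forward direction TiCl4 would promote a formal [3+3] cyclocondensation to salicylate A1.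
- Merits: the oxygen pattern and the C4 bromine of ring A are fixed by the skeleton, not by electrophilic selectivity. No ring is oxidised and no HBr-rich medium is involved. The ether is again made at sp3 carbon.
- Weak points: C2 arrives as an ester carbon that the target does not contain, so saponification and bromodecarboxylation must follow. Ring B of A1 has only the C4' bromine, so C3' and C5' must still be added around a demethylation. The diene needs an alkylation and two silylations and must tolerate TiCl4 beside an ionisable bromo-acetal.
- Comparison: the count is about nine steps against five. In positional certainty on ring A this road is better than the chosen one. The chosen plan sets against it half the length and the fact that the natural ortho/para pattern of a phenol is exactly what ring A needs.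

**Alternative 2:** The diaryl ether is viewed as a xanthene from which C9 has been excised: two carbon–carbon bonds to C9 are broken and C1–O and C6'–O are formed instead. Xanthenol A5 with H2O2 and acid would give the 9-hydroperoxide; Hock rearrangement and hydrolysis would open the central ring to a hydroxy aldehyde, and Dakin oxidation would give diol A4, the extra carbon leaving as formate.
- Merits: the ether linkage is present from the start. Either aryl group may migrate, because both openings converge on A4. A4 already holds the C4' bromine, the one no hydroxyl can direct, so four equivalents of bromine would fill every ortho and para position of both phenols and give 8 directly, with no protecting group and no regiochemical question.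
- Weak points: everything depends on a three-stage cascade on a ring system whose 9-cation is exceptionally stabilised. The hydroperoxide can ionise back at C9–O, and because C9 still bears hydrogen, dehydration to xanthone A6 competes with aryl migration. The Dakin step must work on an aldehyde activated only by an aryloxy group while an electron-rich diphenol sits in peroxide and acid. A5 comes from A6, which needs a clean monobromination.
- Comparison: on paper this road is about one step shorter and ends more cleanly than the chosen one. The chosen plan sets against it a strategic step of a reaction type known for cyclohexanones and a conventional way round each of its risks. If the Hock–Dakin sequence were shown to work on this ring system, this road would be preferable.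

**Alternative 3:** Ring A is cut at C1–C2 and C5–C6. Pyrone A9 supplies C2 to C5 with both bromines, and ketene bis(silyl) acetal A8 supplies C1 and C6 with both oxygens. On heating, A8 would add across C3 and C6 of A9; decarboxylative cycloreversion and loss of silanol would give A7 after aqueous work-up.
- Merits: the plan is convergent, both ring A bromines come from A9 so ring A is never brominated, and the medium is neutral. A7 differs from 6 only by the C3' bromine, which one further bromination para to the methoxy group would add.
- Weak points: the cycloaddition must join the most hindered pair of termini, the acetal carbon with two silyloxy groups and the bromine-bearing C3 of A9. The electronic preference is right, but stepwise conjugate addition or opening of the pyrone could divert material. A8 needs double deprotonation of an aryloxyacetic acid with a strong amide base beside an aryl bromide, and A9 is a multistep preparation. Three steps (bromination, demethylation, bromination) still follow A7.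
- Comparison: this road is better in convergence and does not rely on a directing group for ring A. It is longer, roughly nine steps in all, and its key step is less assured than a brominative aromatisation, which the chosen plan reaches from two commercial compounds in two steps.

Key step: step 3

Remark: 8 is achiral; 3 and 4 are used as racemates, and the single stereocentre of 4 disappears in step 3.

## Route

Step 1
Reactants: 1 5-bromo-2-methoxyphenol
Product: 2 4,5-dibromo-2-methoxyphenol
Conditions: Br2 (1.05 equiv), CH2Cl2, 0 °C
Reagents that add atoms: bromine, BrBr
Why: Electrophilic aromatic bromination; the hydroxyl is the strongest director, its para carbon (C4 of 1, the future C4') is open and less hindered than the ortho carbon lying between OH and Br, and the position para to methoxy is already brominated.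

Step 2
Reactants: 2 4,5-dibromo-2-methoxyphenol; 3 2-chlorocyclohexan-1-one (racemic)
Product: 4 2-(4,5-dibromo-2-methoxyphenoxy)cyclohexan-1-one (racemic)
Conditions: K2CO3 (2 equiv), KI (0.1 equiv), acetone, reflux
Reagents that add atoms: none
Why: Williamson-type SN2 displacement on an α-chloroketone by a phenoxide, accelerated by the adjacent carbonyl and by chloride–iodide exchange; carbonate is too weak a base for Favorskii rearrangement, and the new stereocentre is formed racemic and erased in step 3.

Step 3
Reactants: 4 2-(4,5-dibromo-2-methoxyphenoxy)cyclohexan-1-one (racemic)
Product: 6 2,4-dibromo-6-(4,5-dibromo-2-methoxyphenoxy)phenol, via 2-aryloxyphenol 5 (not isolated)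
Conditions: Br2 (2.05 equiv), glacial AcOH, 20 °C then 80 °C; cool, Br2 (2.05 equiv), 20 °C
Reagents that add atoms: bromine, BrBr
Why: With ring A numbered as in 8 (C1 the carbonyl carbon, C6 the carbon bearing the aryloxy group, C2 the other α-carbon), HBr-catalysed enolisation lets the first portion of Br2 brominate the two α-carbons; loss of HBr at C6, eased by the aryloxy oxygen that stabilises the developing cation, and a second loss of HBr from C2 give a cyclohexadienone that tautomerises to phenol 5. The second portion then substitutes 5 at the only open carbons ortho (C2) and para (C4) to its hydroxyl, a plain electrophilic aromatic bromination. The closest known reaction type is the oxidative aromatisation of cyclohexanones and cyclohexenones to bromophenols by excess bromine in acetic acid. No ring is closed, since the six-membered carbocycle is already present in 4 and is only dehydrogenated, and no stereocentre is formed, the one at C6 of 4 being erased. The step needs bromine on ring A only, and there only at C2 and C4: an enol and a free phenol react far faster than ring B, which has two bromines, two ether oxygens and no hydroxyl, and four equivalents leave no bromine over. Position is fixed because bromine delivered through an enol, a dienol or the phenol can only arrive α or γ to the C1 oxygen, C6 is occupied, and an α-bromine that survives on C2 sits where the target wants it. Cyclodehydration of the aryloxy ketone onto ring B, the benzofuran-forming path of such ketones in strong acid, is not expected because the ortho carbon of ring B is deactivated by two bromines and acetic acid with HBr is far weaker than the condensing acids that reaction needs.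

Step 4
Reactants: 6 2,4-dibromo-6-(4,5-dibromo-2-methoxyphenoxy)phenol
Product: 7 2,4-dibromo-6-(4,5-dibromo-2-hydroxyphenoxy)phenol
Conditions: BBr3 (3 equiv), CH2Cl2, −78 to 20 °C; then H2O
Reagents that add atoms: none
Why: Lewis-acid cleavage of an aryl methyl ether by BBr3, bromide attacking the methyl group of the boron-bound oxonium ion; the diaryl ether and the aryl bromides are inert, and the excess reagent allows for the free phenol.

Step 5
Reactants: 7 2,4-dibromo-6-(4,5-dibromo-2-hydroxyphenoxy)phenol
Product: 8 2,3,4-tribromo-6-(3,5-dibromo-2-hydroxyphenoxy)phenol
Conditions: Br2 (1.0 equiv), AcOH, 20 °C
Reagents that add atoms: bromine, BrBr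
Why: Electrophilic aromatic bromination; C5' is the only unsubstituted carbon ortho or para to either hydroxyl (C2, C4 and C3' are brominated, C6 and C1' carry the ether oxygen), the other C–H carbons are meta to hydroxyl, and one equivalent stops the reaction there.

## Compound list

1 | 5-bromo-2-methoxyphenol | COc1ccc(Br)cc1O | starting material
2 | 4,5-dibromo-2-methoxyphenol | COc1cc(Br)c(Br)cc1O | intermediate
3 | 2-chlorocyclohexan-1-one (racemic) | O=C1CCCCC1Cl | starting material
4 | 2-(4,5-dibromo-2-methoxyphenoxy)cyclohexan-1-one (racemic) | O=C1CCCCC1Oc1cc(Br)c(Br)cc1OC | intermediate
5 | 2-(4,5-dibromo-2-methoxyphenoxy)phenol (not isolated) | COc1cc(Br)c(Br)cc1Oc1ccccc1O | intermediate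
6 | 2,4-dibromo-6-(4,5-dibromo-2-methoxyphenoxy)phenol | Oc1c(Br)cc(Br)cc1Oc1cc(Br)c(Br)cc1OC | intermediate
7 | 2,4-dibromo-6-(4,5-dibromo-2-hydroxyphenoxy)phenol | Oc1c(Br)cc(Br)cc1Oc1cc(Br)c(Br)cc1O | intermediate
8 | 2,3,4-tribromo-6-(3,5-dibromo-2-hydroxyphenoxy)phenol | Oc1c(Br)cc(Br)cc1Oc1cc(Br)c(Br)c(Br)c1O | target

## Step count and risks

Total step count: 5. Longest linear sequence: 5 steps (1 → 2 → 4 → 6 → 7 → 8; 3 is bought).

**Step 3 (key step).**
- Most likely failure: acidolysis of the α-aryloxy ketone before ring A is aromatic. Six equivalents of HBr are released, and bromide attack at the carbonyl-activated C6, or ionisation of a C6-brominated intermediate, would release the ring B phenol.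
- Two further processes could intrude: stalling at α-bromoketones, because loss of HBr without base is slow, and addition of bromine across the enol-ether-like double bond of the intermediate enone, which would place bromine at C5.
- Within the step, dry acetic acid, a nitrogen sweep to remove HBr and the two-portion addition are the first measures.
- Fallback (sets out from 2, comes back at 6): ring A is brought in already aromatic. Phenol 2 displaces fluoride from 2-fluorobenzaldehyde F1 (K2CO3, DMF, 120 °C, SNAr activated by the ortho formyl group) to give 2-(4,5-dibromo-2-methoxyphenoxy)benzaldehyde F2. Baeyer–Villiger oxidation with mCPBA gives 2-(4,5-dibromo-2-methoxyphenoxy)phenyl formate F3, and hydrolysis with aqueous KOH gives phenol 5, now isolated. Two equivalents of Br2 in acetic acid then give 6.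

**Step 2.**
- Most likely failure: slow SN2 at a secondary carbon by a hindered, weakly nucleophilic phenoxide, while base-induced self-condensation and dehydrochlorination consume 3.
- Fallback (sets out from 2, comes back at 4): the phenoxide of 2 opens cyclohexene oxide F4 (K2CO3, DMF, 110 °C) by anti attack to give trans-2-(4,5-dibromo-2-methoxyphenoxy)cyclohexan-1-ol F5 as the racemate. Swern oxidation of the alcohol gives 4.

**Step 1.**
- Most likely failure: competing substitution ortho to the hydroxyl and double bromination, giving isomer mixtures that are hard to separate.
- Fallback (sets out from 1, comes back at 2): symmetry fixes the regiochemistry. O-Methylation of 1 (MeI, K2CO3) gives 4-bromo-1,2-dimethoxybenzene F6. Bromination para to the second methoxy group gives the symmetrical 1,2-dibromo-4,5-dimethoxybenzene F7. Mono-demethylation with NaSEt in DMF, which stops at the monophenoxide, gives 2 whichever methyl group is removed.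

**Step 5.**
- Most likely failure: over-bromination. The wanted carbon is crowded between OH and Br, and pushing conversion could bring in substitution ortho to the ether oxygen on either ring.
- Fallback (sets out from 2, comes back at 8): the two ring B oxygens exchange roles so that the third ring B bromine is placed before the ether is made.
  - One more equivalent of Br2 brominates 2 at the only open carbon ortho to its hydroxyl, giving 2,3,4-tribromo-6-methoxyphenol F8.
  - Tosylation (TsCl, Et3N) gives 2,3,4-tribromo-6-methoxyphenyl 4-methylbenzenesulfonate F9.
  - BBr3, which leaves aryl sulfonates intact, frees the other oxygen to give 2,3,4-tribromo-6-hydroxyphenyl 4-methylbenzenesulfonate F10.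
  - Alkylation with 3 as in step 2 gives 2,3,4-tribromo-6-[(2-oxocyclohexyl)oxy]phenyl 4-methylbenzenesulfonate F11. Sulfonates, unlike acyl groups, do not readily migrate between neighbouring oxygens under carbonate.
  - Brominative aromatisation as in step 3 gives 2,3,4-tribromo-6-(3,5-dibromo-2-hydroxyphenoxy)phenyl 4-methylbenzenesulfonate F12.
  - Saponification of the sulfonate (KOH, aqueous MeOH, reflux) gives 8.

## Further compounds

F1 | step 3 | 2-fluorobenzaldehyde | O=Cc1ccccc1F
F2 | step 3 | 2-(4,5-dibromo-2-methoxyphenoxy)benzaldehyde | O=Cc1ccccc1Oc1cc(Br)c(Br)cc1OC
F3 | step 3 | 2-(4,5-dibromo-2-methoxyphenoxy)phenyl formate | O=COc1ccccc1Oc1cc(Br)c(Br)cc1OC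
F4 | step 2 | cyclohexene oxide (7-oxabicyclo[4.1.0]heptane, cis, meso) | C1CC[C@H]2O[C@H]2C1
F5 | step 2 | trans-2-(4,5-dibromo-2-methoxyphenoxy)cyclohexan-1-ol (racemic, one enantiomer drawn) | O[C@@H]1CCCC[C@H]1Oc1cc(Br)c(Br)cc1OC
F6 | step 1 | 4-bromo-1,2-dimethoxybenzene | COc1ccc(Br)cc1OC
F7 | step 1 | 1,2-dibromo-4,5-dimethoxybenzene | COc1cc(Br)c(Br)cc1OC
F8 | step 5 | 2,3,4-tribromo-6-methoxyphenol | COc1cc(Br)c(Br)c(Br)c1O
F9 | step 5 | 2,3,4-tribromo-6-methoxyphenyl 4-methylbenzenesulfonate | COc1cc(Br)c(Br)c(Br)c1OS(=O)(=O)c1ccc(C)cc1
F10 | step 5 | 2,3,4-tribromo-6-hydroxyphenyl 4-methylbenzenesulfonate | Oc1cc(Br)c(Br)c(Br)c1OS(=O)(=O)c1ccc(C)cc1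
F11 | step 5 | 2,3,4-tribromo-6-[(2-oxocyclohexyl)oxy]phenyl 4-methylbenzenesulfonate (racemic) | O=C1CCCCC1Oc1cc(Br)c(Br)c(Br)c1OS(=O)(=O)c1ccc(C)cc1
F12 | step 5 | 2,3,4-tribromo-6-(3,5-dibromo-2-hydroxyphenoxy)phenyl 4-methylbenzenesulfonate | Oc1c(Br)cc(Br)cc1Oc1cc(Br)c(Br)c(Br)c1OS(=O)(=O)c1ccc(C)cc1
A1 | alternative 1 | ethyl 5-bromo-3-(4-bromo-2-methoxyphenoxy)-2-hydroxybenzoate | CCOC(=O)c1cc(Br)cc(Oc2ccc(Br)cc2OC)c1O
A2 | alternative 1 | 1-ethoxy-4-(4-bromo-2-methoxyphenoxy)-1,3-bis(trimethylsilyloxy)buta-1,3-diene (double-bond geometry not defined) | CCOC(O[Si](C)(C)C)=CC(O[Si](C)(C)C)=COc1ccc(Br)cc1OC
A3 | alternative 1 | 2-bromo-1,1,3,3-tetramethoxypropane | COC(OC)C(Br)C(OC)OC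
A4 | alternative 2 | 5-bromo-2-(2-hydroxyphenoxy)phenol | Oc1ccccc1Oc1ccc(Br)cc1O
A5 | alternative 2 | 2-bromo-9H-xanthen-9-ol (racemic) | OC1c2ccccc2Oc2ccc(Br)cc21
A6 | alternative 2 | 2-bromo-9H-xanthen-9-one | O=C1c2ccccc2Oc2ccc(Br)cc21
A7 | alternative 3 | 2,4-dibromo-6-(4-bromo-2-methoxyphenoxy)phenol | Oc1c(Br)cc(Br)cc1Oc1ccc(Br)cc1OC
A8 | alternative 3 | 1,1-bis(trimethylsilyloxy)-2-(4-bromo-2-methoxyphenoxy)ethene | C[Si](C)(C)OC(O[Si](C)(C)C)=COc1ccc(Br)cc1OC
A9 | alternative 3 | 3,5-dibromo-2H-pyran-2-one | O=C1OC=C(Br)C=C1Br
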